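**Retrosynthetic overview**
1. Target 22 ⇐ monocyclic iodo‑alkynyl lactone 19 in one pot: Pd‑catalysed carbonylative alkynylation (CO becomes C3) closes the ten‑membered carbocycle as a 4‑silyloxy‑ynone; amine, then acid, turns it into the 3(2H)‑furanone and removes both silyl ethers.
2. 19 ⇐ iodo‑enal 4 + allylic bromide 17 by indium Barbier allylation/lactonisation (C6–C7 bond; sets C6 and C7; first ring).
3. 17 ⇐ aldehyde 14 by Baylis–Hillman reaction and SN2′ bromination; 14 ⇐ acetone + 2,2‑dimethoxyacetaldehyde (proline aldol sets C8), ethynyl Grignard (chelation sets C10), tigloyl chloride.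
4. 4 ⇐ 2‑butyne‑1,4‑diol by monosilylation, hydroxyl‑directed trans‑hydroalumination/iodination and MnO2 oxidation.
5. Ring order: α‑methylene‑γ‑lactone (step 10), then ten‑membered carbocycle and furanone together (step 11).

Assumption: the SMILES is taken literally, i.e. (6S,7R,8R,10R) with a cis‑fused C6/C7 lactone; germacrane numbering is used in the comments (C1 ketone, C2=C3, C4=C5, C6–O lactone, C7, C8–O‑tiglate, C9, C10 quaternary, C11=C13, C12 lactone C=O, C14 methyl, C15 CH2OH).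

**Step 1**
Reactants: 1 2‑butyne‑1,4‑diol
Product: 2 4‑{[tert‑butyl(dimethyl)silyl]oxy}but‑2‑yn‑1‑ol
Conditions: NaH (1.0 equiv), THF, 0 °C to rt; then TBSCl (1.0 equiv), rt
Reagents that add atoms: tert‑butyldimethylsilyl chloride CC(C)(C)[Si](C)(C)Cl
Why: Monosilylation of a symmetrical diol through its sparingly soluble mono‑sodium alkoxide (Williamson‑type O‑silylation) gives the mono‑TBS ether with little bis‑silylation; no stereocentre is formed.

**Step 2**
Reactants: 2 mono‑TBS butynediol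
Product: 3 (2Z)‑4‑{[tert‑butyl(dimethyl)silyl]oxy}‑3‑iodobut‑2‑en‑1‑ol
Conditions: Red‑Al (1.5 equiv), THF, 0 °C to rt; then I2, −78 °C to 0 °C
Reagents that add atoms: iodine II
Why: Hydroxyl‑directed trans‑hydroalumination of the propargylic alcohol puts aluminium on the distal alkyne carbon (C4) and iodinolysis proceeds with retention, giving the (Z)‑γ‑iodoallylic alcohol with iodine cis to C6, the geometry that later places C3 cis to C6.

**Step 3**
Reactants: 3 (Z)‑iodoallylic alcohol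
Product: 4 (2Z)‑4‑{[tert‑butyl(dimethyl)silyl]oxy}‑3‑iodobut‑2‑enal
Conditions: MnO2 (15 equiv), CH2Cl2, rt, dark
Reagents that add atoms: none
Why: Allylic oxidation with MnO2 gives the enal without touching the vinyl iodide or silyl ether and without Z/E isomerisation.

**Step 4**
Reactants: 5 acetone; 6 2,2‑dimethoxyacetaldehyde
Product: 7 (4R)‑4‑hydroxy‑5,5‑dimethoxypentan‑2‑one
Conditions: L‑proline (30 mol%), acetone (solvent), 6 as 60% aq. solution, rt, 48 h
Reagents that add atoms: none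
Why: Proline‑catalysed direct aldol (List–Barbas type); the (S)‑proline enamine of acetone attacks the Re face of the activated aldehyde through the hydrogen‑bonded enamine transition state, setting C8 as (R).

**Step 5**
Reactants: 7 (R)‑aldol; 8 ethynylmagnesium bromide
Product: 9 (3R,5R)‑6,6‑dimethoxy‑3‑methylhex‑1‑yne‑3,5‑diol
Conditions: 8 (2.5 equiv, 0.5 M in THF), THF, −78 to −20 °C; sat. aq. NH4Cl
Reagents that add atoms: none
Why: The first equivalent of Grignard forms the magnesium β‑alkoxide, whose six‑membered chelate with the ketone is attacked axially by the second (Cram–Reetz 1,3‑chelation control), giving the 1,3‑anti diol with C10 = (R); the dr is expected to be moderate (about 4:1) and the minor C10 epimer is removed by chromatography.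

**Step 6**
Reactants: 9 anti‑diol; 10 (2E)‑2‑methylbut‑2‑enoyl chloride (tigloyl chloride)
Product: 11 (2R,4R)‑4‑hydroxy‑1,1‑dimethoxy‑4‑methylhex‑5‑yn‑2‑yl (2E)‑2‑methylbut‑2‑enoate
Conditions: 10 (1.2 equiv), pyridine, DMAP (10 mol%), CH2Cl2, 0 °C to rt
Reagents that add atoms: none
Why: DMAP‑catalysed acylation discriminates between the secondary C8 hydroxyl and the tertiary propargylic C10 hydroxyl, installing the tiglate early so that no late ester exchange is needed; no stereocentre is touched.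

**Step 7**
Reactants: 11 mono‑tiglate acetal
Product: 14 (2R,4R)‑4‑methyl‑1‑oxo‑4‑[(triethylsilyl)oxy]hex‑5‑yn‑2‑yl (2E)‑2‑methylbut‑2‑enoate, via TES ether acetal 12 (not isolated), via collidinium salt 13 (not isolated)
Conditions: TESOTf (3.5 equiv), 2,4,6‑collidine (5 equiv), CH2Cl2, 0 °C; then H2O, rt
Reagents that add atoms: triethylsilyl trifluoromethanesulfonate CC[Si](CC)(CC)OS(=O)(=O)C(F)(F)F; water O
Why: TESOTf/collidine silylates the tertiary alcohol and in the same flask converts the dimethyl acetal into a collidinium salt that water hydrolyses to the aldehyde under non‑acidic conditions (Fujioka–Kita acetal cleavage), so the C10 oxygen is blocked before the γ‑hydroxy aldehyde could close to a lactol and C8 is not epimerised.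

**Step 8**
Reactants: 14 α‑tigloyloxy aldehyde; 15 methyl acrylate
Product: 16 methyl (4R,6R)‑3‑hydroxy‑6‑methyl‑2‑methylidene‑4‑{[(2E)‑2‑methylbut‑2‑enoyl]oxy}‑6‑[(triethylsilyl)oxy]oct‑7‑ynoate (both C3 epimers)
Conditions: 15 (5 equiv), DABCO (1 equiv), 1,4‑dioxane/H2O (1:1), rt, 24 h
Reagents that add atoms: none
Why: Morita–Baylis–Hillman reaction of the activated aldehyde with methyl acrylate attaches C11–C13; the new carbinol centre (C7) forms as a mixture that is erased in the next step.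

**Step 9**
Reactants: 16 Baylis–Hillman adduct
Product: 17 methyl (2Z,4R,6R)‑2‑(bromomethyl)‑6‑methyl‑4‑{[(2E)‑2‑methylbut‑2‑enoyl]oxy}‑6‑[(triethylsilyl)oxy]oct‑2‑en‑7‑ynoate
Conditions: NBS (1.5 equiv), Me2S (1.8 equiv), CH2Cl2, 0 °C to rt
Reagents that add atoms: N‑bromosuccinimide O=C1CCC(=O)N1Br
Why: Corey–Kim‑type activation of the allylic alcohol followed by SN2′ attack of bromide gives the favoured (Z)‑2‑(bromomethyl)enoate with C8 cis to CH2Br, the geometry needed for a syn‑selective allylation.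

**Step 10**
Reactants: 4 (Z)‑iodo‑enal; 17 allylic bromide
Product: 19 (1R,3R)‑1‑[(2R,3R)‑2‑[(1Z)‑3‑{[tert‑butyl(dimethyl)silyl]oxy}‑2‑iodoprop‑1‑en‑1‑yl]‑4‑methylidene‑5‑oxooxolan‑3‑yl]‑3‑methyl‑3‑[(triethylsilyl)oxy]pent‑4‑yn‑1‑yl (2E)‑2‑methylbut‑2‑enoate, via syn‑hydroxy ester 18 (not isolated)
Conditions: In powder (1.5 equiv), THF/sat. aq. NH4Cl (3:1), rt; then PPTS (10 mol%), toluene, 50 °C
Reagents that add atoms: none
Why: Indium‑mediated Barbier allylation: the (Z)‑2‑(methoxycarbonyl)allylindium reacts at its γ‑carbon through a chair Zimmerman–Traxler transition state to give the syn adduct (cis‑lactone after ring closure) and is predicted to attack anti to the C9 branch of the A(1,3)‑locked C8 centre (H eclipsed; OTig on the reacting face), setting C6 and C7 in the target's configuration before acid‑catalysed lactonisation closes the first ring.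

**Step 11**
Reactants: 19 iodo‑alkynyl lactone
Product: 22 target, (6S,7R,8R,10R)‑15‑hydroxy‑1‑oxo‑3,10‑epoxygermacra‑2,4Z,11(13)‑trien‑12,6‑olide 8‑O‑tiglate, via macrocyclic ynone 20 (not isolated), via macrocyclic enaminone 21 (not isolated)
Conditions: PdCl2(PPh3)2 (10 mol%), CuI (10 mol%), Et3N (5 equiv), CO (1 atm), THF, 40 °C, syringe‑pump addition of 19 (final 2 mM); then Et2NH (1.2 equiv), 0 °C, 20 min; then 2 M aq. HCl/THF, rt
Reagents that add atoms: carbon monoxide [C-]#[O+]; water O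
Why: Proposed new method: oxidative addition of Pd(0) to the vinyl iodide (Z geometry retained), CO insertion to the acyl‑palladium and copper‑assisted coupling with the tethered terminal alkyne close the ten‑membered ring as a cross‑conjugated ynone, because the competing direct coupling would give a far more strained nine‑membered enyne; Et2NH then adds to the ynone β‑carbon (C1) much faster than to the α‑methylene lactone, and aqueous HCl hydrolyses the vinylogous amide, cleaves both silyl ethers and lets the C10 hydroxyl close onto C3 with loss of water, so carbocycle and 3(2H)‑furanone form in one pot with no stereocentre touched; the closest known reaction types are the carbonylative Sonogashira coupling, intramolecular carbonylative Stille macrocyclisation, the amine‑mediated isomerisation of 4‑hydroxyalk‑2‑ynones to 3(2H)‑furanones and the acid‑induced desilylation–cyclodehydration of α′‑silyloxy 1,3‑diketones.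

**Compound list**
1 | 2‑butyne‑1,4‑diol | OCC#CCO | starting material
2 | 4‑{[tert‑butyl(dimethyl)silyl]oxy}but‑2‑yn‑1‑ol | OCC#CCO[Si](C)(C)C(C)(C)C | intermediate
3 | (2Z)‑4‑{[tert‑butyl(dimethyl)silyl]oxy}‑3‑iodobut‑2‑en‑1‑ol | OC/C=C(\I)CO[Si](C)(C)C(C)(C)C | intermediate
4 | (2Z)‑4‑{[tert‑butyl(dimethyl)silyl]oxy}‑3‑iodobut‑2‑enal | O=C/C=C(\I)CO[Si](C)(C)C(C)(C)C | intermediate
5 | acetone | CC(C)=O | starting material
6 | 2,2‑dimethoxyacetaldehyde | COC(OC)C=O | starting material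
7 | (4R)‑4‑hydroxy‑5,5‑dimethoxypentan‑2‑one | CC(=O)C[C@@H](O)C(OC)OC | intermediate
8 | ethynylmagnesium bromide | C#C[Mg]Br | starting material
9 | (3R,5R)‑6,6‑dimethoxy‑3‑methylhex‑1‑yne‑3,5‑diol | C#C[C@@](C)(C[C@@H](O)C(OC)OC)O | intermediate
10 | (2E)‑2‑methylbut‑2‑enoyl chloride (tigloyl chloride) | C/C=C(\C)C(Cl)=O | starting material
11 | (2R,4R)‑4‑hydroxy‑1,1‑dimethoxy‑4‑methylhex‑5‑yn‑2‑yl (2E)‑2‑methylbut‑2‑enoate | C#C[C@@](C)(C[C@@H](OC(=O)/C(C)=C/C)C(OC)OC)O | intermediate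
12 | (2R,4R)‑1,1‑dimethoxy‑4‑methyl‑4‑[(triethylsilyl)oxy]hex‑5‑yn‑2‑yl (2E)‑2‑methylbut‑2‑enoate | C#C[C@@](C)(C[C@@H](OC(=O)/C(C)=C/C)C(OC)OC)O[Si](CC)(CC)CC | intermediate
13 | 1‑{(2R,4R)‑1‑methoxy‑4‑methyl‑2‑{[(2E)‑2‑methylbut‑2‑enoyl]oxy}‑4‑[(triethylsilyl)oxy]hex‑5‑yn‑1‑yl}‑2,4,6‑trimethylpyridinium triflate (C1 epimers) | C#C[C@@](C)(C[C@@H](OC(=O)/C(C)=C/C)C(OC)[n+]1c(C)cc(C)cc1C)O[Si](CC)(CC)CC.[O-]S(=O)(=O)C(F)(F)F | intermediate
14 | (2R,4R)‑4‑methyl‑1‑oxo‑4‑[(triethylsilyl)oxy]hex‑5‑yn‑2‑yl (2E)‑2‑methylbut‑2‑enoate | C#C[C@@](C)(C[C@@H](OC(=O)/C(C)=C/C)C=O)O[Si](CC)(CC)CC | intermediate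
15 | methyl acrylate | C=CC(=O)OC | starting material
16 | methyl (4R,6R)‑3‑hydroxy‑6‑methyl‑2‑methylidene‑4‑{[(2E)‑2‑methylbut‑2‑enoyl]oxy}‑6‑[(triethylsilyl)oxy]oct‑7‑ynoate (C3 epimers) | C#C[C@@](C)(C[C@@H](OC(=O)/C(C)=C/C)C(O)C(=C)C(=O)OC)O[Si](CC)(CC)CC | intermediate
17 | methyl (2Z,4R,6R)‑2‑(bromomethyl)‑6‑methyl‑4‑{[(2E)‑2‑methylbut‑2‑enoyl]oxy}‑6‑[(triethylsilyl)oxy]oct‑2‑en‑7‑ynoate | C#C[C@@](C)(C[C@@H](OC(=O)/C(C)=C/C)/C=C(\CBr)C(=O)OC)O[Si](CC)(CC)CC | intermediate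
18 | methyl (3S,4R,6R)‑3‑[(1R,2Z)‑4‑{[tert‑butyl(dimethyl)silyl]oxy}‑1‑hydroxy‑3‑iodobut‑2‑en‑1‑yl]‑6‑methyl‑2‑methylidene‑4‑{[(2E)‑2‑methylbut‑2‑enoyl]oxy}‑6‑[(triethylsilyl)oxy]oct‑7‑ynoate | C=C(C(=O)OC)[C@@H]([C@@H](O)/C=C(\I)CO[Si](C)(C)C(C)(C)C)[C@H](OC(=O)/C(C)=C/C)C[C@](C)(C#C)O[Si](CC)(CC)CC | intermediate
19 | (1R,3R)‑1‑[(2R,3R)‑2‑[(1Z)‑3‑{[tert‑butyl(dimethyl)silyl]oxy}‑2‑iodoprop‑1‑en‑1‑yl]‑4‑methylidene‑5‑oxooxolan‑3‑yl]‑3‑methyl‑3‑[(triethylsilyl)oxy]pent‑4‑yn‑1‑yl (2E)‑2‑methylbut‑2‑enoate | C=C1C(=O)O[C@@H](/C=C(\I)CO[Si](C)(C)C(C)(C)C)[C@H]1[C@H](OC(=O)/C(C)=C/C)C[C@](C)(C#C)O[Si](CC)(CC)CC | intermediate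
20 | (6S,7R,8R,10R)‑15‑(TBS‑oxy)‑10‑(TES‑oxy)‑3‑oxogermacra‑4Z,11(13)‑dien‑1‑yn‑12,6‑olide 8‑O‑tiglate (ten‑membered ynone, cis‑fused lactone) | C=C1C(=O)O[C@H]2/C=C(/CO[Si](C)(C)C(C)(C)C)C(=O)C#C[C@@](C)(C[C@@H](OC(=O)/C(C)=C/C)[C@@H]12)O[Si](CC)(CC)CC | intermediate
21 | (6S,7R,8R,10R)‑1‑(diethylamino)‑15‑(TBS‑oxy)‑10‑(TES‑oxy)‑3‑oxogermacra‑1,4Z,11(13)‑trien‑12,6‑olide 8‑O‑tiglate (C1=C2 geometry not defined) | C=C1C(=O)O[C@H]2/C=C(/CO[Si](C)(C)C(C)(C)C)C(=O)C=C(N(CC)CC)[C@@](C)(C[C@@H](OC(=O)/C(C)=C/C)[C@@H]12)O[Si](CC)(CC)CC | intermediate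
22 | (6S,7R,8R,10R)‑15‑hydroxy‑1‑oxo‑3,10‑epoxygermacra‑2,4Z,11(13)‑trien‑12,6‑olide 8‑O‑[(2E)‑2‑methylbut‑2‑enoate] | C=C1C(=O)O[C@H]2/C=C(/CO)C3=CC(=O)[C@@](C)(C[C@@H](OC(=O)/C(C)=C/C)[C@@H]12)O3 | target

**Step count and risks**
Total step count: 11 (steps 1–3 to aldehyde 4; steps 4–9 to bromide 17; steps 10–11 union and ring closure). Longest linear sequence: 8 steps (steps 4–11, from 5 and 6 to 22).

Three steps most likely to fail:

Step 11 (ring‑closing carbonylation: oligomerisation, direct coupling, or amine addition to the methylene lactone could defeat it). Fallback, setting out from 4 and 16 and coming back at 20: reverse the order of the ring‑forming events. Couple 4 and 16 intermolecularly under the same carbonylative Sonogashira conditions (PdCl2(PPh3)2, CuI, Et3N, CO 1 atm, THF, rt) to the acyclic enal ynone F1. Convert its allylic alcohol with NBS/Me2S into the (Z)‑allylic bromide F2. Add F2 slowly to indium powder in THF/aq. NH4Cl so that an intramolecular Barbier allylation closes the ten‑membered ring as the macrocyclic hydroxy ester F3, which lactonises (PPTS) to the macrocyclic ynone 20. Compound 20 is then isolated and taken through the Et2NH and aq. HCl stages of step 11 to 22.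

Step 10 (Barbier allylation: the δ‑acyloxy allylindium may undergo reductive 1,4‑elimination to a diene, or the C8 centre may give poor facial control). Fallback, setting out from 16 and coming back at 19: replace the allylindium by an isolable allylboronate. Acetylate 16 (Ac2O, pyridine, DMAP) to the acetate F4. Carry out a copper‑catalysed SN2′ borylation (B2pin2, CuCl, KOAc, DMF) to the (E)‑allylboronate F5, which keeps C8 cis to the CH2 group. Heat F5 with aldehyde 4 (toluene, 60 °C); the closed chair allylboration gives after work‑up the same syn hydroxy ester 18, which is lactonised (PPTS) to 19.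

Step 8 (Baylis–Hillman reaction on an α‑acyloxy aldehyde: slow, and the amine may epimerise C8). Fallback, setting out from 14 and coming back at 16: use a stoichiometric vinyl‑metal in place of amine catalysis. Hydroaluminate methyl propiolate with DIBAL‑H/NMO (THF, 0 °C) to the α‑(methoxycarbonyl)vinylalane F6 and add it to 14 at 0 °C; aqueous work‑up gives 16 without exposing the aldehyde to base.

**Further compounds**
F1 | step 11 | methyl (4R,6R)‑3‑hydroxy‑6‑methyl‑2‑methylidene‑4‑(tigloyloxy)‑6‑(triethylsilyloxy)‑9‑oxo‑10‑[(TBS‑oxy)methyl]‑12‑oxododec‑10Z‑en‑7‑ynoate (acyclic enal ynone) | O=C/C=C(/CO[Si](C)(C)C(C)(C)C)C(=O)C#C[C@@](C)(C[C@@H](OC(=O)/C(C)=C/C)C(O)C(=C)C(=O)OC)O[Si](CC)(CC)CC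
F2 | step 11 | (Z)‑allylic bromide of F1 (methyl 2‑(bromomethyl)‑2Z‑enoate terminus) | O=C/C=C(/CO[Si](C)(C)C(C)(C)C)C(=O)C#C[C@@](C)(C[C@@H](OC(=O)/C(C)=C/C)/C=C(\CBr)C(=O)OC)O[Si](CC)(CC)CC
F3 | step 11 | macrocyclic hydroxy ester (ten‑membered ynone carrying C6‑OH and the C7 methyl acrylate unit) | C=C(C(=O)OC)[C@H]1[C@@H](O)/C=C(/CO[Si](C)(C)C(C)(C)C)C(=O)C#C[C@@](C)(C[C@H]1OC(=O)/C(C)=C/C)O[Si](CC)(CC)CC
F4 | step 10 | methyl (4R,6R)‑3‑acetoxy‑6‑methyl‑2‑methylidene‑4‑(tigloyloxy)‑6‑(triethylsilyloxy)oct‑7‑ynoate | C#C[C@@](C)(C[C@@H](OC(=O)/C(C)=C/C)C(OC(C)=O)C(=C)C(=O)OC)O[Si](CC)(CC)CC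
F5 | step 10 | methyl (2E,4R,6R)‑6‑methyl‑2‑[(4,4,5,5‑tetramethyl‑1,3,2‑dioxaborolan‑2‑yl)methyl]‑4‑(tigloyloxy)‑6‑(triethylsilyloxy)oct‑2‑en‑7‑ynoate | C#C[C@@](C)(C[C@@H](OC(=O)/C(C)=C/C)/C=C(\CB1OC(C)(C)C(C)(C)O1)C(=O)OC)O[Si](CC)(CC)CC
F6 | step 8 | methyl 2‑[bis(2‑methylpropyl)alumanyl]prop‑2‑enoate | C=C(C(=O)OC)[Al](CC(C)C)CC(C)C
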